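**Retrosynthetic overview**

1. The target is a tricoumarin: central coumarin A carries C8' of umbelliferone unit B (primed atoms) at C6 and, through O7, C3'' of umbelliferone unit C (double-primed atoms). The plan rests on the C6–C8' biaryl bond: C8' is the carbon at which umbelliferone accepts a formyl group, so that formyl carbon is kept and becomes C6 of ring A, whose benzene ring carries two meta oxygens (on C7 and C8a) that must end up differently substituted.
2. End game: O-demethylation at O7' and O7''; the pyranone of A by Wittig lactonization of a salicylaldehyde, itself obtained by formylation at C4a and chelation-directed de-ethylation of the oxygen on C8a.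
3. Pyranone of C by Perkin–Oglialoro condensation of the O7-acetic acid with 2-hydroxy-4-methoxybenzaldehyde.
4. Benzene ring of A by photochemical Wolff rearrangement of a coumarinyl enone diazoketone and benzannulation with ethoxyacetylene; this forms C7–C8, C4a–C8a and C6–C7 and delivers O7 free and the C8a oxygen as its ethyl ether.
5. Diazoketone from umbelliferone by C8 formylation, O-methylation, Wittig olefination to the methyl enone and detrifluoroacetylative diazo transfer. Ring order: B (bought), benzene ring of A, pyranone of C, pyranone of A.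

Key step: step 5

Assumption: the C6–C8' axis has three ortho substituents but the target is drawn without axial configuration, so the axis is not controlled and the material is taken as racemic or freely rotating.

**Route**

Step 1
Reactants: 1 umbelliferone (7-hydroxychromen-2-one)
Product: 2 7-hydroxy-2-oxochromene-8-carbaldehyde
Conditions: hexamethylenetetramine, CF3CO2H, 90 °C; then aq. HCl, 60 °C
Reagents that add atoms: hexamethylenetetramine, C1N2CN3CN1CN(C2)C3; water, O
Why: Duff formylation, in which the iminium ion from protonated hexamethylenetetramine attacks C8, the ortho position of the 7-hydroxyl at which umbelliferone is known to react, and hydrolysis releases the aldehyde.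

Step 2
Reactants: 2 7-hydroxy-2-oxochromene-8-carbaldehyde
Product: 3 7-methoxy-2-oxochromene-8-carbaldehyde
Conditions: MeI, K2CO3, DMF, 40 °C
Reagents that add atoms: iodomethane, CI
Why: Williamson etherification of the phenoxide caps O7' as a methyl ether that should survive every later step until the final BBr3 treatment.

Step 3
Reactants: 3 7-methoxy-2-oxochromene-8-carbaldehyde; 4 1-(triphenylphosphoranylidene)propan-2-one
Product: 5 (E)-4-(7-methoxy-2-oxochromen-8-yl)but-3-en-2-one
Conditions: toluene, 100 °C
Reagents that add atoms: none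
Why: Wittig olefination with a stabilized acyl ylide should give the E enone and leaves the lactone untouched.

Step 4
Reactants: 5 (E)-4-(7-methoxy-2-oxochromen-8-yl)but-3-en-2-one
Product: 7 (E)-1-diazo-4-(7-methoxy-2-oxochromen-8-yl)but-3-en-2-one, via trifluoroacetyl diketone 6 (not isolated)
Conditions: LiN(SiMe3)2, THF, −78 °C; CF3CO2CH2CF3, −78 °C; aq. HCl work-up; then 4-AcNHC6H4SO2N3, Et3N, H2O (1 equiv), MeCN, rt
Reagents that add atoms: 4-acetamidobenzenesulfonyl azide, CC(=O)Nc1ccc(cc1)S(=O)(=O)N=[N+]=[N-]; 2,2,2-trifluoroethyl trifluoroacetate, O=C(OCC(F)(F)F)C(F)(F)F (its trifluoroacetyl group stays in 6 only and is lost again)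
Why: Trifluoroacetylation of the methyl ketone (Claisen condensation) activates it for Regitz-type detrifluoroacetylative diazo transfer, which places the diazo group on the former methyl carbon and avoids the acid chloride and diazomethane route, in which diazomethane can add across the conjugated alkene.

Step 5
Reactants: 7 (E)-1-diazo-4-(7-methoxy-2-oxochromen-8-yl)but-3-en-2-one; 8 ethoxyacetylene
Product: 13 8-(4-ethoxy-2-hydroxyphenyl)-7-methoxychromen-2-one, via vinylketene 9 (not isolated), via cyclobutenone 10 (not isolated), via dienylketene 11 (not isolated), via cyclohexadienone 12 (not isolated)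
Conditions: 8 (3 equiv), ClCH2CH2Cl, hν (420 nm LED), rt; then 80 °C
Reagents that add atoms: none
Why: Irradiation expels N2 from 7 and the alkenyl group shifts from the carbonyl carbon to the diazo carbon (photochemical Wolff rearrangement, which joins C5 to C4a) to give vinylketene 9. The electron-rich terminal carbon of ethoxyacetylene attacks the ketene carbonyl carbon and the (2+2) cycloaddition gives cyclobutenone 10, forming C7–C8 and C4a–C8a. Four-electron electrocyclic opening of 10 gives dienylketene 11, whose six-electron disrotatory electrocyclization closes the only new ring, the benzene ring of A, through the C6–C7 bond, and tautomerization of dienone 12 gives phenol 13. The closest known reaction type is the Danheiser benzannulation in its photochemical diazoketone form, which converts unsaturated α-diazoketones and alkoxyalkynes into 3-alkoxyphenols. No stereocenter remains, since the sp3 carbons of 10 and 12 are racemic and are erased on aromatization. The step needs regiocontrol in the ketene–alkyne addition, secured by the polarization of the ynol ether (hydrogen at C8 between the oxygens, ethoxy on C8a, free hydroxyl on C7 next to the aryl group), and selective excitation of the diazoketone, secured by light beyond the absorption edge of the 7-methoxycoumarin chromophore.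

Step 6
Reactants: 13 8-(4-ethoxy-2-hydroxyphenyl)-7-methoxychromen-2-one; 14 tert-butyl bromoacetate
Product: 15 tert-butyl 2-[5-ethoxy-2-(7-methoxy-2-oxochromen-8-yl)phenoxy]acetate
Conditions: K2CO3, DMF, 40 °C
Reagents that add atoms: none
Why: Williamson etherification of the only free phenol (O7) with a reactive α-bromo ester under hydroxide-free conditions that do not open the lactone.

Step 7
Reactants: 15 tert-butyl 2-[5-ethoxy-2-(7-methoxy-2-oxochromen-8-yl)phenoxy]acetate
Product: 16 2-[5-ethoxy-2-(7-methoxy-2-oxochromen-8-yl)phenoxy]acetic acid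
Conditions: CF3CO2H, CH2Cl2, rt
Reagents that add atoms: none
Why: Acidolysis of the tert-butyl ester with loss of isobutene frees the acid without base, so the lactone is not opened.

Step 8
Reactants: 16 2-[5-ethoxy-2-(7-methoxy-2-oxochromen-8-yl)phenoxy]acetic acid; 17 2-hydroxy-4-methoxybenzaldehyde
Product: 18 8-{4-ethoxy-2-[(7-methoxy-2-oxochromen-3-yl)oxy]phenyl}-7-methoxychromen-2-one
Conditions: Ac2O, Et3N, 120 °C
Reagents that add atoms: none
Why: Perkin–Oglialoro condensation under dehydrating conditions joins the activated α-methylene of the aryloxyacetic acid to the aldehyde carbon and its carboxyl to the salicyl oxygen, closing the pyranone of ring C with the aryloxy group at C3''.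

Step 9
Reactants: 18 8-{4-ethoxy-2-[(7-methoxy-2-oxochromen-3-yl)oxy]phenyl}-7-methoxychromen-2-one
Product: 19 2-ethoxy-5-(7-methoxy-2-oxochromen-8-yl)-4-[(7-methoxy-2-oxochromen-3-yl)oxy]benzaldehyde
Conditions: Cl2CHOMe, TiCl4, CH2Cl2, −10 to 0 °C; then H2O
Reagents that add atoms: dichloromethyl methyl ether, COC(Cl)Cl; water, O
Why: Rieche formylation is an electrophilic aromatic substitution that should select C4a, the position ortho to the ethoxy group and para to O7 on the only benzene ring not deactivated by a pyranone, while C8 is shielded between two ether groups.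

Step 10
Reactants: 19 2-ethoxy-5-(7-methoxy-2-oxochromen-8-yl)-4-[(7-methoxy-2-oxochromen-3-yl)oxy]benzaldehyde
Product: 20 2-hydroxy-5-(7-methoxy-2-oxochromen-8-yl)-4-[(7-methoxy-2-oxochromen-3-yl)oxy]benzaldehyde
Conditions: BCl3, CH2Cl2, −78 to 0 °C; then H2O
Reagents that add atoms: none
Why: BCl3 chelates between the formyl oxygen and the ortho ethoxy oxygen, so chloride dealkylates only this ether (chelation-controlled ether cleavage) and the two non-chelated methyl ethers and the diaryl-type ether should stay.

Step 11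
Reactants: 20 2-hydroxy-5-(7-methoxy-2-oxochromen-8-yl)-4-[(7-methoxy-2-oxochromen-3-yl)oxy]benzaldehyde; 21 ethyl 2-(triphenylphosphoranylidene)acetate
Product: 23 6-(7-methoxy-2-oxochromen-8-yl)-7-[(7-methoxy-2-oxochromen-3-yl)oxy]chromen-2-one, via hydroxycinnamate ester 22 (not isolated)
Conditions: PhNEt2, 210 °C
Reagents that add atoms: none
Why: Wittig olefination of the salicylaldehyde with the stabilized ylide, followed at this temperature by E/Z equilibration and lactonization with loss of ethanol, is the standard one-pot coumarin synthesis and closes the pyranone of ring A.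

Step 12
Reactants: 23 6-(7-methoxy-2-oxochromen-8-yl)-7-[(7-methoxy-2-oxochromen-3-yl)oxy]chromen-2-one
Product: 24 6-(7-hydroxy-2-oxochromen-8-yl)-7-[(7-hydroxy-2-oxochromen-3-yl)oxy]chromen-2-one (CNP0215289.0)
Conditions: BBr3, CH2Cl2, −78 °C to rt; then H2O
Reagents that add atoms: none
Why: BBr3 cleaves both aryl methyl ethers by bromide attack on the O-methyl group of the boron–ether complex, whereas the three lactones and the aryl–O–vinyl ether are inert to it.

**Compound list**

1 | umbelliferone (7-hydroxychromen-2-one) | Oc1ccc2ccc(=O)oc2c1 | starting material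
2 | 7-hydroxy-2-oxochromene-8-carbaldehyde | O=Cc1c(O)ccc2ccc(=O)oc12 | intermediate
3 | 7-methoxy-2-oxochromene-8-carbaldehyde | COc1ccc2ccc(=O)oc2c1C=O | intermediate
4 | 1-(triphenylphosphoranylidene)propan-2-one | CC(=O)C=P(c1ccccc1)(c1ccccc1)c1ccccc1 | starting material
5 | (E)-4-(7-methoxy-2-oxochromen-8-yl)but-3-en-2-one | CC(=O)/C=C/c1c(OC)ccc2ccc(=O)oc12 | intermediate
6 | (E)-1,1,1-trifluoro-6-(7-methoxy-2-oxochromen-8-yl)hex-5-ene-2,4-dione | O=C(CC(=O)/C=C/c1c(OC)ccc2ccc(=O)oc12)C(F)(F)F | intermediate (not isolated)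
7 | (E)-1-diazo-4-(7-methoxy-2-oxochromen-8-yl)but-3-en-2-one | [N-]=[N+]=CC(=O)/C=C/c1c(OC)ccc2ccc(=O)oc12 | intermediate
8 | ethoxyacetylene | C#COCC | starting material
9 | (E)-4-(7-methoxy-2-oxochromen-8-yl)buta-1,3-dien-1-one | O=C=C/C=C/c1c(OC)ccc2ccc(=O)oc12 | intermediate (not isolated)
10 | 3-ethoxy-4-[(E)-2-(7-methoxy-2-oxochromen-8-yl)ethenyl]cyclobut-2-en-1-one (racemic) | CCOC1=CC(=O)C1/C=C/c1c(OC)ccc2ccc(=O)oc12 | intermediate (not isolated)
11 | (3E,5E)-3-ethoxy-6-(7-methoxy-2-oxochromen-8-yl)hexa-1,3,5-trien-1-one (ketene carbon and C5 cis across C3=C4) | O=C=C/C(OCC)=C\C=C\c1c(OC)ccc2ccc(=O)oc12 | intermediate (not isolated)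
12 | 3-ethoxy-6-(7-methoxy-2-oxochromen-8-yl)cyclohexa-2,4-dien-1-one (racemic) | O=C1C=C(OCC)C=CC1c1c(OC)ccc2ccc(=O)oc12 | intermediate (not isolated)
13 | 8-(4-ethoxy-2-hydroxyphenyl)-7-methoxychromen-2-one | CCOc1ccc(-c2c(OC)ccc3ccc(=O)oc23)c(O)c1 | intermediate
14 | tert-butyl bromoacetate | CC(C)(C)OC(=O)CBr | starting material
15 | tert-butyl 2-[5-ethoxy-2-(7-methoxy-2-oxochromen-8-yl)phenoxy]acetate | CCOc1ccc(-c2c(OC)ccc3ccc(=O)oc23)c(OCC(=O)OC(C)(C)C)c1 | intermediate
16 | 2-[5-ethoxy-2-(7-methoxy-2-oxochromen-8-yl)phenoxy]acetic acid | CCOc1ccc(-c2c(OC)ccc3ccc(=O)oc23)c(OCC(=O)O)c1 | intermediate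
17 | 2-hydroxy-4-methoxybenzaldehyde | COc1ccc(C=O)c(O)c1 | starting material
18 | 8-{4-ethoxy-2-[(7-methoxy-2-oxochromen-3-yl)oxy]phenyl}-7-methoxychromen-2-one | CCOc1ccc(-c2c(OC)ccc3ccc(=O)oc23)c(Oc2cc3ccc(OC)cc3oc2=O)c1 | intermediate
19 | 2-ethoxy-5-(7-methoxy-2-oxochromen-8-yl)-4-[(7-methoxy-2-oxochromen-3-yl)oxy]benzaldehyde | CCOc1cc(Oc2cc3ccc(OC)cc3oc2=O)c(-c2c(OC)ccc3ccc(=O)oc23)cc1C=O | intermediate
20 | 2-hydroxy-5-(7-methoxy-2-oxochromen-8-yl)-4-[(7-methoxy-2-oxochromen-3-yl)oxy]benzaldehyde | Oc1cc(Oc2cc3ccc(OC)cc3oc2=O)c(-c2c(OC)ccc3ccc(=O)oc23)cc1C=O | intermediate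
21 | ethyl 2-(triphenylphosphoranylidene)acetate | CCOC(=O)C=P(c1ccccc1)(c1ccccc1)c1ccccc1 | starting material
22 | ethyl (E)-3-{2-hydroxy-5-(7-methoxy-2-oxochromen-8-yl)-4-[(7-methoxy-2-oxochromen-3-yl)oxy]phenyl}prop-2-enoate (E isomer drawn; it equilibrates and lactonizes in the flask) | CCOC(=O)/C=C/c1cc(-c2c(OC)ccc3ccc(=O)oc23)c(Oc2cc3ccc(OC)cc3oc2=O)cc1O | intermediate (not isolated)
23 | 6-(7-methoxy-2-oxochromen-8-yl)-7-[(7-methoxy-2-oxochromen-3-yl)oxy]chromen-2-one | O=c1ccc2cc(-c3c(OC)ccc4ccc(=O)oc34)c(Oc3cc4ccc(OC)cc4oc3=O)cc2o1 | intermediate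
24 | 6-(7-hydroxy-2-oxochromen-8-yl)-7-[(7-hydroxy-2-oxochromen-3-yl)oxy]chromen-2-one | O=c1ccc2cc(-c3c(O)ccc4ccc(=O)oc34)c(Oc3cc4ccc(O)cc4oc3=O)cc2o1 | target

**Step count and risks**

Total step count: 12. Longest linear sequence: 12 steps (1 to 24).

Steps most likely to fail:

1. Step 5. The coumarin C3'=C4' bond may enter its own photochemistry (dimerization or cycloaddition with the alkyne), the phenol being formed may capture the vinylketene as an ester, or the sequence may stall at the cyclobutenone. Fallback: make the C6–C8' bond by cross-coupling and return to the route at 13.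
 - Setting out from 1, iodination at C8 (I2, KI, aq. NH3) should give 7-hydroxy-8-iodochromen-2-one F1, and methylation (MeI, K2CO3, DMF) 8-iodo-7-methoxychromen-2-one F2.
 - Separately, commercial 4-bromoresorcinol is mono-ethylated at the unhindered hydroxyl para to bromine (EtI, K2CO3, acetone) to give 2-bromo-5-ethoxyphenol F3.
 - Miyaura borylation of F3 (bis(pinacolato)diboron, PdCl2(dppf), KOAc, dioxane, 90 °C) gives 5-ethoxy-2-(4,4,5,5-tetramethyl-1,3,2-dioxaborolan-2-yl)phenol F4.
 - Suzuki–Miyaura coupling of F2 with F4 (Pd(OAc)2, 2-dicyclohexylphosphino-2',6'-dimethoxybiphenyl, K3PO4, toluene/H2O, 80 °C) should deliver 13, with the oxygens already differentiated as in the main route.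

2. Step 9. The electrophile may spread over the three alkoxy-substituted benzene rings or enter at C8 between the two oxygens, and TiCl4 bound to the lactone carbonyls may slow the substitution. Fallback: formylate before ring C exists, when the free O7 hydroxyl is the strongest para director and only one activated arene is present; the sequence sets out from 13 and returns at 19.
 - Vilsmeier–Haack formylation of 13 (POCl3, DMF, MeCN, 0 °C to rt; aq. NaOAc) should give 2-ethoxy-4-hydroxy-5-(7-methoxy-2-oxochromen-8-yl)benzaldehyde F5.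
 - Alkylation with 14 (K2CO3, DMF) gives tert-butyl 2-[5-ethoxy-4-formyl-2-(7-methoxy-2-oxochromen-8-yl)phenoxy]acetate F6.
 - Acidolysis (CF3CO2H, CH2Cl2) gives 2-[5-ethoxy-4-formyl-2-(7-methoxy-2-oxochromen-8-yl)phenoxy]acetic acid F7.
 - Perkin–Oglialoro condensation of F7 with an excess of 17 (Ac2O, Et3N, 120 °C) should give 19 directly.

3. Step 10. Selectivity among the three alkyl aryl ethers may erode, or de-ethylation may stay incomplete because BCl3 is tied up by the four carbonyl groups. Fallback: make the selectivity unnecessary; the sequence sets out from 19 and returns at 24.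
 - Excess BBr3 (CH2Cl2, −78 °C to rt; then H2O) cleaves the ethyl and both methyl ethers of 19 to give 2-hydroxy-5-(7-hydroxy-2-oxochromen-8-yl)-4-[(7-hydroxy-2-oxochromen-3-yl)oxy]benzaldehyde F8.
 - Wittig lactonization of F8 with 21 (PhNEt2, 210 °C), a reaction that tolerates free phenols as in the preparation of 7-hydroxycoumarins from 2,4-dihydroxybenzaldehydes, should give 24 directly.

**Further compounds**

F1 | step 5 | 7-hydroxy-8-iodochromen-2-one | Oc1ccc2ccc(=O)oc2c1I
F2 | step 5 | 8-iodo-7-methoxychromen-2-one | COc1ccc2ccc(=O)oc2c1I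
F3 | step 5 | 2-bromo-5-ethoxyphenol | CCOc1ccc(Br)c(O)c1
F4 | step 5 | 5-ethoxy-2-(4,4,5,5-tetramethyl-1,3,2-dioxaborolan-2-yl)phenol | CCOc1ccc(B2OC(C)(C)C(C)(C)O2)c(O)c1
F5 | step 9 | 2-ethoxy-4-hydroxy-5-(7-methoxy-2-oxochromen-8-yl)benzaldehyde | CCOc1cc(O)c(-c2c(OC)ccc3ccc(=O)oc23)cc1C=O
F6 | step 9 | tert-butyl 2-[5-ethoxy-4-formyl-2-(7-methoxy-2-oxochromen-8-yl)phenoxy]acetate | CCOc1cc(OCC(=O)OC(C)(C)C)c(-c2c(OC)ccc3ccc(=O)oc23)cc1C=O
F7 | step 9 | 2-[5-ethoxy-4-formyl-2-(7-methoxy-2-oxochromen-8-yl)phenoxy]acetic acid | CCOc1cc(OCC(=O)O)c(-c2c(OC)ccc3ccc(=O)oc23)cc1C=O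
F8 | step 10 | 2-hydroxy-5-(7-hydroxy-2-oxochromen-8-yl)-4-[(7-hydroxy-2-oxochromen-3-yl)oxy]benzaldehyde | Oc1cc(Oc2cc3ccc(O)cc3oc2=O)c(-c2c(O)ccc3ccc(=O)oc23)cc1C=O
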